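The numbers in the tables stem from a simulated flask on assumed constants; noise was put on by code.

1. Wednesday's flask holds 37 mM of starting material and 0.18 mM of free catalyst, and about half of that starting material has become target.

common to all: starting material 37 mM; free catalyst 0.18 mM

|  | second substrate | capture agent | remark | time |
|---|---|---|---|---|
| Wednesday's | 37 mM | 0.74 mM | the very flask that is asked about, followed so far |  |
| Friday's | 37 mM | 1.1 mM | run made earlier |  |
| flask | 37.0 mM | 0.740 mM |  | 1.0 h |

| run | time / min | target / % | starting material / % |
|---|---|---|---|
| Wednesday's | 12.0 | 37.4 | 62.7 |
| Wednesday's | 25.0 | 45.7 | 54.7 |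
| Wednesday's | 40.0 | 48.4 | 52.0 |
| Wednesday's | 50.0 | 48.2 | 51.6 |
| Wednesday's | 60.0 | 48.0 | 51.5 |
| Friday's | 0.417 | 3.0 | 97.3 |
| Friday's | 0.667 | 4.3 | 95.7 |
| Friday's | 1.33 | 8.7 | 91.5 |
| Friday's | 2.50 | 13.5 | 86.0 |
| Friday's | 5.00 | 21.5 | 78.2 |

(standard deviation of a reading: 0.3 percentage points)

- target taken out counts as made
- additions bring no volume worth counting

- larch: at 1.0 h add starting material, 50.0% of the amount charged, then wait 30 min
- oak: at 1.0 h take out 90% of the target then present, then wait 30 min
- ash: change nothing and wait 30 min more
- cedar: at 1.0 h add free catalyst, 100% of the amount charged, then wait 30 min

1. target, in percent of the starting material first charged, at 1.0 h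
2. which option adds most target ("none" when 2 percentage points or less is all one gets) (larch / oak / ash / cedar / none)
3. target present, with what was taken out counted in, in percent of the starting material first charged, after larch
4. target present, with what was taken out counted in, in percent of the starting material first charged, after oak

2. Friday's flask, with more capture agent, slows early. Compounding the share of its first 1.33 min gives 29.0% at 5.00 min, but I read 21.5%, well short of Wednesday's plateau. So I read that plateau as lost catalyst.

3. I carry one quantity: the charge share, the part of the starting material present that one charge of catalyst turns into target. I take the rate as pseudo-first-order in starting material. The last three readings give 48.2%, which is also my value for 1.0 h.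

4. Target stands still from 40.0 min to 60.0 min within the scatter of 0.3 percentage points. Larch gives about twice the starting material, but that doubles a pace too small to read, so I expect its gain to stay within 2 points. Oak and ash add no catalyst.

5. Cedar's ceiling is the starting material left, for a total of 99.7%. A bare floor is no gain. I tighten it: if the fresh charge converts, in the allowed time, the share Wednesday's made by 25.0 min, it adds 24 points, for a total of 71.7%.

6. The forecast gives 48.2% (47.8% to 48.6%), cedar, 48.8% after larch and 48.5% after oak: “The plateau is therefore dead catalyst, not equilibrium.” Its about 65% after cedar stands outside my bracket.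

7. The flask gives 48.5% at 1.0 h, 48.7% after larch and 48.6% after oak. The best option is cedar, which adds 29 points.

    starting material + free catalyst ⇌ catalyst intermediate A (K = 470 /M, k = 9.70 /M/s)
    catalyst intermediate A → free catalyst + target (k = 6.10 /s)
    second substrate + free catalyst ⇌ catalyst intermediate B (K = 11.0 /M, k = 140 /M/s)
    catalyst intermediate B → free catalyst + second product (k = 0.330 /s)
    catalyst intermediate B + capture agent → trapped intermediate (k = 7.70 /M/s)
    free catalyst → spent catalyst (k = 7.90 × 10⁻⁴ /s)

Cedar's gain lies inside my bracket, above the 24 points floor. For a flask like this one with 0.45 mM of free catalyst, the charge share predicts 80.7%, and that flask gives 87.9%. In this flask at 5.09 min, catalyst intermediate B has a half-life of 2.1 s for going on to free catalyst and second product, against 2.2 min for capture, a ratio of 62.9. At 60.0 min, trapped intermediate holds 69.7% of the catalyst and spent catalyst 30.1%.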